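**Assumption:** the SMILES fixes the target as the ent-labdane with 5β-H, 9β-H, 10α-CH3 and 8β-CHO (1R,2S,4aS,8aS); labdane numbering (C-1 to C-20) is used for the skeleton throughout.

## Retrosynthetic overview

1. Target 18 ⇐ acid unmasking of 17 (enol ether = C-17 aldehyde, acetonide = 18,19-diol) ⇐ desaturation of the lactone ⇐ Wittig C-17 homologation of 8-ketone 14.
2. 14 ⇐ radical (Giese) addition of the C-11 iodide to tulipalin A ⇐ key step: iodonium-triggered semipinacol ring expansion of vinyl carbinol 11, a 1,2-shift of quaternary C-10 from C-8 to C-9 that turns the cyclopentanol into ring B.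
3. 11 ⇐ trans-hydrindanone 7 ⇐ one-flask [3+3] dianion annulation of keto malonate 4 with 1-chloro-3-iodopropane (ring A and the C-10 quaternary centre).
4. 4 ⇐ asymmetric Michael addition of dimethyl malonate to 2-methylcyclopent-2-enone (sets C-5).
5. Ring order: cyclopentanone (bought) → ring A → ring B by expansion; the butenolide ring is brought in intact as tulipalin A.

## Route

Step 1
Reactants: 1 malonic acid
Product: 2 dimethyl malonate
Conditions: MeOH (solvent), H2SO4 (cat.), reflux
Reagents that add atoms: methanol, CO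
Why: Fischer esterification, driven to the diester by the large excess of methanol.

Step 2
Reactants: 2 dimethyl malonate; 3 2-methylcyclopent-2-en-1-one
Product: 4 dimethyl 2-[(1S,2R)-2-methyl-3-oxocyclopentyl]malonate
Conditions: N-(9-anthracenylmethyl)-O-allylcinchoninium or -cinchonidinium bromide (10 mol %; whichever pseudo-enantiomer delivers the 1S adduct), solid K2CO3, toluene, −20 °C
Reagents that add atoms: none
Why: Asymmetric phase-transfer Michael addition, known for malonates and 2-alkylcyclopentenones, in which the chiral ammonium–malonate ion pair attacks one enone face to set C-5 while the α-methyl centre settles as the trans epimer.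

Step 3
Reactants: 4 dimethyl 2-[(1S,2R)-2-methyl-3-oxocyclopentyl]malonate; 5 1-chloro-3-iodopropane
Product: 7 dimethyl (3aS,7aR)-7a-methyl-1-oxooctahydro-4H-indene-4,4-dicarboxylate, via chloropropyl keto malonate 6 (not isolated)
Conditions: LiN(SiMe3)2 (1.95 equiv), THF, −78 → 25 °C, 1 h; then 5, DMPU, −40 → 0 °C; then NaI (cat.), 50 °C
Reagents that add atoms: none
Why: Proposed new method: a one-flask, trans-selective [3+3] annulation through a site-differentiated dianion, in which the slight deficit of base lets the ketone enolate equilibrate to the tetrasubstituted C-10 enolate beside the malonate anion, the more basic enolate carbon is alkylated first by the iodide terminus (Hauser rule) anti to the C-5 malonate group to set the C-10 quaternary centre, and the malonate anion then closes ring A on the chloride by 6-exo-tet alkylation; the closest known reactions are Hauser/Weiler dianion alkylations and the conjugate-addition/enolate-alkylation coupling of 2-methylcyclopentenone.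

Step 4
Reactants: 7 dimethyl (3aS,7aR)-7a-methyl-1-oxooctahydro-4H-indene-4,4-dicarboxylate; 8 vinylmagnesium bromide
Product: 10 (1S,3aR,7aR)-1-ethenyl-4,4-bis(hydroxymethyl)-7a-methyloctahydro-1H-inden-1-ol, via vinyl carbinol diester 9 (not isolated)
Conditions: THF, −78 → 0 °C; then LiAlH4, 0 → 40 °C; aq. NaOH work-up
Reagents that add atoms: none
Why: Grignard 1,2-addition to the ketone (much faster than attack on the neopentyl esters at low temperature) from the face anti to the angular methyl, followed by LiAlH4 reduction of the malonate to the 1,3-diol; the carbinol configuration is lost later.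

Step 5
Reactants: 10 (1S,3aR,7aR)-1-ethenyl-4,4-bis(hydroxymethyl)-7a-methyloctahydro-1H-inden-1-ol
Product: 11 acetonide of 10 (spiro 2,2-dimethyl-1,3-dioxane on C-4; tertiary vinyl carbinol free)
Conditions: Me2C(OMe)2, pyridinium p-toluenesulfonate (cat.), CH2Cl2, 25 °C
Reagents that add atoms: 2,2-dimethoxypropane, COC(C)(C)OC
Why: Acid-catalysed transacetalisation gives the six-membered acetonide of the 1,3-diol, while the hindered tertiary alcohol does not react.

Step 6
Reactants: 11 acetonide of 10; 12 tulipalin A (α-methylene-γ-butyrolactone)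
Product: 14 18,19-O-isopropylidene-8-oxo-17-nor-ent-labdan-16,15-olide, via iodo ketone 13 (not isolated)
Conditions: N-iodosuccinimide, CH2Cl2, −20 °C, dark; then 12 (5 equiv), Bu3SnH (slow addition), AIBN (cat.), benzene, 80 °C; then DBU (cat.), CH2Cl2, 25 °C
Reagents that add atoms: N-iodosuccinimide, O=C1CCC(=O)N1I (its iodine is carried only by intermediate 13)
Why: Halonium-induced semipinacol ring expansion (the D-homoannulation type known for 17-vinyl-17-hydroxy steroids), in which the iodonium ion of the vinyl group is opened by a 1,2-shift of the electron-rich quaternary C-10 from C-8 to C-9 to give the cyclohexanone of ring B with C-11 as CH2I; Giese addition of the C-11 radical to 12 then forms C-11–C-12, and DBU epimerises C-9 (α to the ketone) to the equatorial side chain (9β-H).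

Step 7
Reactants: 14 18,19-O-isopropylidene-8-oxo-17-nor-ent-labdan-16,15-olide
Product: 15 18,19-O-isopropylidene-17-methoxy-ent-labd-8(17)-en-16,15-olide
Conditions: Ph3P(CH2OMe)Cl, KN(SiMe3)2, THF, 0 → 25 °C
Reagents that add atoms: (methoxymethyl)triphenylphosphonium chloride, COC[P+](c1ccccc1)(c1ccccc1)c1ccccc1.[Cl-]
Why: Wittig methoxymethylenation installs C-17 as a masked aldehyde; the non-stabilised ylide reacts with the ketone far faster than with the lactone, and C-9 is already in its thermodynamic configuration.

Step 8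
Reactants: 15 18,19-O-isopropylidene-17-methoxy-ent-labd-8(17)-en-16,15-olide
Product: 17 18,19-O-isopropylidene-17-methoxy-ent-labda-8(17),13-dien-16,15-olide, via selenide 16 (not isolated)
Conditions: LiN(i-Pr)2, THF, −78 °C; PhSeBr; then NaIO4, NaHCO3, MeOH/H2O, 0 → 25 °C
Reagents that add atoms: phenylselanyl bromide, Br[Se]c1ccccc1 (its PhSe group is carried only by intermediate 16)
Why: α-Selenenylation of the lactone enolate (the only acidic site) and selenoxide syn-elimination into the ring give the α-substituted butenolide; periodate is used because it does not epoxidise the enol ether.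

Step 9
Reactants: 17 18,19-O-isopropylidene-17-methoxy-ent-labda-8(17),13-dien-16,15-olide
Product: 18 (1R,2S,4aS,8aS)-5,5-bis(hydroxymethyl)-8a-methyl-1-[2-(2-oxo-2,5-dihydrofuran-3-yl)ethyl]decahydronaphthalene-2-carbaldehyde (target)
Conditions: 2 M aq. HCl, THF, 25 → 40 °C
Reagents that add atoms: water, O
Why: Acid hydrolysis of the enol ether and the acetonide, with acid-catalysed enolisation equilibrating C-8 to the equatorial aldehyde trans to the equatorial C-9 side chain; the butenolide is acid-stable.

## Compound list

1 | malonic acid | OC(=O)CC(=O)O | starting material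
2 | dimethyl malonate | COC(=O)CC(=O)OC | intermediate
3 | 2-methylcyclopent-2-en-1-one | CC1=CCCC1=O | starting material
4 | dimethyl 2-[(1S,2R)-2-methyl-3-oxocyclopentyl]malonate | C[C@@H]1[C@@H](C(C(=O)OC)C(=O)OC)CCC1=O | intermediate
5 | 1-chloro-3-iodopropane | ClCCCI | starting material
6 | dimethyl 2-[(1R,2R)-2-(3-chloropropyl)-2-methyl-3-oxocyclopentyl]malonate | C[C@@]1(CCCCl)[C@@H](C(C(=O)OC)C(=O)OC)CCC1=O | intermediate (not isolated)
7 | dimethyl (3aS,7aR)-7a-methyl-1-oxooctahydro-4H-indene-4,4-dicarboxylate (trans-fused) | C[C@@]12CCCC(C(=O)OC)(C(=O)OC)[C@H]1CCC2=O | intermediate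
8 | vinylmagnesium bromide | C=C[Mg]Br | starting material
9 | dimethyl (1S,3aS,7aR)-1-ethenyl-1-hydroxy-7a-methyloctahydro-4H-indene-4,4-dicarboxylate | C[C@@]12CCCC(C(=O)OC)(C(=O)OC)[C@H]1CC[C@]2(O)C=C | intermediate (not isolated)
10 | (1S,3aR,7aR)-1-ethenyl-4,4-bis(hydroxymethyl)-7a-methyloctahydro-1H-inden-1-ol | C[C@@]12CCCC(CO)(CO)[C@H]1CC[C@]2(O)C=C | intermediate
11 | acetonide of 10 (spiro 2,2-dimethyl-1,3-dioxane at C-4; 1S,3aR,7aR) | C[C@@]12CCCC3(COC(C)(C)OC3)[C@H]1CC[C@]2(O)C=C | intermediate
12 | tulipalin A (3-methylideneoxolan-2-one) | C=C1CCOC1=O | starting material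
13 | 11-iodo-18,19-O-isopropylidene-8-oxo-12,13,14,15,16,17-hexanor-ent-labdane (5β-H, 10α-CH3; C-9 epimers) | C[C@@]12CCCC3(COC(C)(C)OC3)[C@H]1CCC(=O)C2CI | intermediate (not isolated)
14 | 18,19-O-isopropylidene-8-oxo-17-nor-ent-labdan-16,15-olide (5β-H, 9β-H, 10α-CH3; both C-13 epimers) | C[C@@]12CCCC3(COC(C)(C)OC3)[C@H]1CCC(=O)[C@H]2CCC1CCOC1=O | intermediate
15 | 18,19-O-isopropylidene-17-methoxy-ent-labd-8(17)-en-16,15-olide (E/Z mixture; both C-13 epimers) | C[C@@]12CCCC3(COC(C)(C)OC3)[C@H]1CCC(=COC)[C@H]2CCC1CCOC1=O | intermediate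
16 | 13-(phenylselanyl) derivative of 15 | C[C@@]12CCCC3(COC(C)(C)OC3)[C@H]1CCC(=COC)[C@H]2CCC1([Se]c4ccccc4)CCOC1=O | intermediate (not isolated)
17 | 18,19-O-isopropylidene-17-methoxy-ent-labda-8(17),13-dien-16,15-olide | C[C@@]12CCCC3(COC(C)(C)OC3)[C@H]1CCC(=COC)[C@H]2CCC1=CCOC1=O | intermediate
18 | (1R,2S,4aS,8aS)-5,5-bis(hydroxymethyl)-8a-methyl-1-[2-(2-oxo-2,5-dihydrofuran-3-yl)ethyl]decahydronaphthalene-2-carbaldehyde | C[C@@]12CCCC(CO)(CO)[C@H]1CC[C@H](C=O)[C@H]2CCC1=CCOC1=O | target

## Step count and risks

Total steps: 9. Longest linear sequence: 9.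

The three steps most likely to fail are steps 3, 6 and 8.

The annulation of step 3 (the proposed new step) can fail in three ways: the malonate anion may be alkylated first (which would then close to the cis-fused ring), the C-7 enolate may react, or O-alkylation may occur. The fallback uses known chemistry and replaces steps 2 and 3; it sets out from 2 and 3 and comes back to the route at 7. Compound 2 is allylated (NaH, allyl bromide) to dimethyl 2-allylmalonate F1, which has no acidic hydrogen after addition. A LiAl(binaphtholate)2-catalysed tandem Michael–aldol reaction of F1, 3 and acetaldehyde then gives the trans β-hydroxy ketone dimethyl 2-allyl-2-[(1S,2S)-2-(1-hydroxyethyl)-2-methyl-3-oxocyclopentyl]malonate F2. Dehydration with Burgess reagent gives the vinyl ketone dimethyl 2-allyl-2-[(1S,2R)-2-ethenyl-2-methyl-3-oxocyclopentyl]malonate F3, and ring-closing metathesis with the second-generation Grubbs catalyst gives the cyclohexene dimethyl (3aS,7aR)-7a-methyl-1-oxo-2,3,3a,7a-tetrahydro-1H-indene-4,4(5H)-dicarboxylate F4. Hydrogenation (H2, Pd on carbon) delivers 7.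

The ring expansion of step 6 may give the iodo epoxide instead of the 1,2-shift, the CH2 carbon C-7 may migrate instead of C-10, and the C-11 radical may be reduced or undergo a 1,2-acyl shift before it adds to 12. The fallback sets out from 11 and comes back to the route at 13. Directed epoxidation (VO(acac)2, t-BuOOH) gives the epoxy alcohol F5, and a Lewis acid (ZnBr2, CH2Cl2, −78 → 0 °C) induces the known epoxy alcohol semipinacol ring expansion to the 9-(hydroxymethyl) 8-ketone F6. Iodination (I2, PPh3, imidazole) gives 13, which is carried through the radical addition and epimerisation as before.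

The desaturation of step 8 may give the exocyclic alkylidene lactone (elimination toward C-12), and the oxidant may damage the enol ether. The fallback sets out from 15 and comes back to the route at 17. The lactone is converted (LiN(i-Pr)2, Me3SiCl) into its silyl ketene acetal F7, which is dehydrosilylated with Pd(OAc)2 in MeCN (Saegusa–Ito type); any exocyclic isomer is moved into the ring with RhCl3·3H2O in ethanol.

## Further compounds

F1 | step 3 | dimethyl 2-allylmalonate | C=CCC(C(=O)OC)C(=O)OC
F2 | step 3 | dimethyl 2-allyl-2-[(1S,2S)-2-(1-hydroxyethyl)-2-methyl-3-oxocyclopentyl]malonate (carbinol epimers) | C[C@@]1(C(C)O)[C@@H](C(CC=C)(C(=O)OC)C(=O)OC)CCC1=O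
F3 | step 3 | dimethyl 2-allyl-2-[(1S,2R)-2-ethenyl-2-methyl-3-oxocyclopentyl]malonate | C[C@@]1(C=C)[C@@H](C(CC=C)(C(=O)OC)C(=O)OC)CCC1=O
F4 | step 3 | dimethyl (3aS,7aR)-7a-methyl-1-oxo-2,3,3a,7a-tetrahydro-1H-indene-4,4(5H)-dicarboxylate | C[C@@]12C=CCC(C(=O)OC)(C(=O)OC)[C@H]1CCC2=O
F5 | step 6 | epoxy alcohol from 11 (1-oxiranyl carbinol; epoxide epimers) | C[C@@]12CCCC3(COC(C)(C)OC3)[C@H]1CC[C@]2(O)C1CO1
F6 | step 6 | 11-hydroxy-18,19-O-isopropylidene-8-oxo-12,13,14,15,16,17-hexanor-ent-labdane (C-9 epimers) | C[C@@]12CCCC3(COC(C)(C)OC3)[C@H]1CCC(=O)C2CO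
F7 | step 8 | trimethylsilyl ketene acetal of lactone 15 | C[C@@]12CCCC3(COC(C)(C)OC3)[C@H]1CCC(=COC)[C@H]2CCC1=C(O[Si](C)(C)C)OCC1
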